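**Plan**

- Retrosynthesis: the acrolein is unmasked last from a dimethyl acetal and the two tiglates are taken back to a diol. The dihydrofuran ring is then cut at O1–C2 and at C3a–C3 together, leaving an ortho-metalated, O-silylated (R)-4-(1-silyloxyethyl)phenol and the C5 enal OHC–CH=C(CH2OAc)CH(OMe)2.
- Enabling feature: C3 is a benzylic carbinol ortho to the ring oxygen O1 (an arylated aldehyde), and C2 is an allylic ether carbon next to the exocyclic C(=CH2) (an allyl electrophile after 1,3-transposition). The O1–C2–C3–O unit with its C(=CH2)–CHO branch is therefore a γ-acetoxy enal taken up by a phenol acting as C,O-bis-nucleophile.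
- Forward: the arene (3 steps) and the enal (2 steps) are joined in one flask by enantioselective aryl transfer to the aldehyde and palladium-catalysed allylic etherification. This closes the dihydrofuran, the only ring made in the route; bis-tigloylation and acetal hydrolysis finish.
- Stereochemistry: the side-chain carbinol comes from a Corey–Bakshi–Shibata reduction, C3 from the chiral amino alcohol catalyst of the aryl transfer, and C2 from the C3 carbinol (trans ring closure).

Key step: step 6

Remark: the C5 enal is drawn and used as its E isomer; a Z fraction would give the same carbinol configuration and the same allylpalladium unit in the key step, so it need not be removed.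

**Route**

Step 1
Reactants: 1 1-(3-bromo-4-hydroxyphenyl)ethan-1-one
Product: 2 1-{3-bromo-4-[(tert-butyldimethylsilyl)oxy]phenyl}ethan-1-one
Conditions: TBSCl, imidazole, DMF, rt
Reagents that add atoms: tert-butyldimethylsilyl chloride, CC(C)(C)[Si](C)(C)Cl
Why: Imidazole-promoted silyl ether formation masks the acidic phenol for the borane reduction and the later bromine–lithium exchange, and no stereocentre is formed.

Step 2
Reactants: 2 1-{3-bromo-4-[(tert-butyldimethylsilyl)oxy]phenyl}ethan-1-one
Product: 3 (1R)-1-{3-bromo-4-[(tert-butyldimethylsilyl)oxy]phenyl}ethan-1-ol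
Conditions: (S)-2-methyl-CBS-oxazaborolidine (10 mol%), BH3·SMe2, THF, −20 °C
Reagents that add atoms: none
Why: Corey–Bakshi–Shibata reduction of an aryl methyl ketone, in which the (S)-oxazaborolidine–borane complex binds the ketone with the aryl group as the large substituent and should deliver hydride to give the (R)-carbinol, as with acetophenone.

Step 3
Reactants: 3 (1R)-1-{3-bromo-4-[(tert-butyldimethylsilyl)oxy]phenyl}ethan-1-ol
Product: 4 tert-butyl{2-bromo-4-[(1R)-1-(triethylsilyloxy)ethyl]phenoxy}dimethylsilane
Conditions: TESCl, imidazole, DMF, 0 °C to rt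
Reagents that add atoms: chlorotriethylsilane, CC[Si](Cl)(CC)CC
Why: Silyl ether formation at oxygen leaves the stereocentre untouched, and the triethylsilyl group should survive the organolithium and organozinc stages and fall off with fluoride together with the aryl silyl ether.

Step 4
Reactants: 5 3-bromo-1,1-dimethoxypropan-2-one
Product: 6 3,3-dimethoxy-2-oxopropyl acetate
Conditions: KOAc, DMF, rt
Reagents that add atoms: potassium acetate, CC(=O)[O-].[K+]
Why: SN2 displacement of an activated α-bromo ketone by acetate installs the future allylic leaving group, and no stereocentre is involved.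

Step 5
Reactants: 6 3,3-dimethoxy-2-oxopropyl acetate
Product: 7 (2E)-2-(dimethoxymethyl)-4-oxobut-2-en-1-yl acetate
Conditions: Ph3P=CHCHO, toluene, 80 °C
Reagents that add atoms: (triphenylphosphoranylidene)acetaldehyde, O=CC=P(c1ccccc1)(c1ccccc1)c1ccccc1
Why: Wittig olefination of a ketone made electrophilic by its α-acetoxy and α,α-dimethoxy groups with the stabilized formyl ylide should give the enal, mainly with the aldehyde trans to the bulkier dimethoxymethyl group.

Step 6
Reactants: 4 tert-butyl{2-bromo-4-[(1R)-1-(triethylsilyloxy)ethyl]phenoxy}dimethylsilane, 7 (2E)-2-(dimethoxymethyl)-4-oxobut-2-en-1-yl acetate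
Product: 12 (2R,3S)-2-(3,3-dimethoxyprop-1-en-2-yl)-5-[(1R)-1-hydroxyethyl]-2,3-dihydro-1-benzofuran-3-ol, via aryllithium 8 (not isolated), via butyl(aryl)zinc 9 (not isolated), via allylic alcohol 10 (not isolated), via desilylated triol 11 (not isolated)
Conditions: n-BuLi, t-BuOMe, −78 °C; ZnCl2; n-BuLi; N,N,N′,N′-tetraethylethylenediamine (TEEDA), toluene; (−)-MIB [(2S)-3-exo-morpholinoisoborneol, 5 mol%], 7, 0 °C; then MeOH; Pd(PPh3)4 (5 mol%), TBAF, THF, 0 °C to rt
Reagents that add atoms: none
Why: Bromine–lithium exchange and transmetalation give butyl(aryl)zinc 9, whose aryl group is transferred to the aldehyde of 7 under amino alkoxide catalysis to form C3a–C3 (alcohol 10 after the methanol quench); fluoride then frees the phenoxide of 11, zerovalent palladium ionizes the allylic acetate, and the phenoxide attacks the allyl terminus next to the carbinol to form O1–C2 and the exocyclic methylene. The closest known reaction types are the catalytic enantioselective arylzinc addition to enals and the intramolecular Tsuji–Trost O-allylation of phenols, the whole being the oxygenated counterpart of the classical phenoxide/1,4-dihalobut-2-ene dihydrobenzofuran annulation. The dihydrofuran ring closes in the 5-exo mode on the allylpalladium unit, which is preferred over attack at the CH2 terminus (seven-membered ring). C3 is set by the catalyst, since (−)-MIB should direct the aryl group to the Si face of the aldehyde as in its other organozinc additions and so give the (4R) carbinol of 10 (3S in 12); C2 is set by C3, because closure through the less eclipsed transition state puts the alkenyl group trans to the hydroxyl, and re-ionization of the allyl aryl ether should drain any cis isomer to the more stable trans product. The step needs aryl over butyl transfer and 1,2- over 1,4-addition (secured by the faster transfer of sp2 groups from mixed zinc reagents and by the β,β-disubstituted enal) and attack by the phenol oxygen and not by the two alcohols (secured by its acidity and by the ring size).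

Step 7
Reactants: 12 (2R,3S)-2-(3,3-dimethoxyprop-1-en-2-yl)-5-[(1R)-1-hydroxyethyl]-2,3-dihydro-1-benzofuran-3-ol
Product: 13 (1R)-1-[(2R,3S)-2-(3,3-dimethoxyprop-1-en-2-yl)-3-{[(2E)-2-methylbut-2-enoyl]oxy}-2,3-dihydro-1-benzofuran-5-yl]ethyl (2E)-2-methylbut-2-enoate
Conditions: tigloyl chloride, Et3N, DMAP (cat.), CH2Cl2, 0 °C to rt
Reagents that add atoms: (2E)-2-methylbut-2-enoyl chloride (tigloyl chloride), C/C=C(/C(Cl)=O)C
Why: DMAP-catalysed O-acylation of both secondary alcohols breaks no C–O bond at a stereocentre, the E geometry comes with the reagent, and the trans ring (C2–H syn to the C3 ester) offers no anti-periplanar hydrogen for elimination to the benzofuran.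

Step 8
Reactants: 13 (1R)-1-[(2R,3S)-2-(3,3-dimethoxyprop-1-en-2-yl)-3-{[(2E)-2-methylbut-2-enoyl]oxy}-2,3-dihydro-1-benzofuran-5-yl]ethyl (2E)-2-methylbut-2-enoate
Product: 14 (1R)-1-[(2R,3S)-3-{[(2E)-2-methylbut-2-enoyl]oxy}-2-(3-oxoprop-1-en-2-yl)-2,3-dihydro-1-benzofuran-5-yl]ethyl (2E)-2-methylbut-2-enoate
Conditions: PPTS (cat.), acetone/H2O, rt
Reagents that add atoms: water, O
Why: Acid-catalysed hydrolysis of an allylic dimethyl acetal under buffered conditions should be much faster than ionization of the benzylic esters, and it frees the 2-substituted acrolein last, without nucleophiles present and without touching a stereocentre.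

**Compound list**

1 | 1-(3-bromo-4-hydroxyphenyl)ethan-1-one | CC(=O)c1ccc(O)c(Br)c1 | starting material
2 | 1-{3-bromo-4-[(tert-butyldimethylsilyl)oxy]phenyl}ethan-1-one | CC(=O)c1ccc(O[Si](C)(C)C(C)(C)C)c(Br)c1 | intermediate
3 | (1R)-1-{3-bromo-4-[(tert-butyldimethylsilyl)oxy]phenyl}ethan-1-ol | C[C@@H](O)c1ccc(O[Si](C)(C)C(C)(C)C)c(Br)c1 | intermediate
4 | tert-butyl{2-bromo-4-[(1R)-1-(triethylsilyloxy)ethyl]phenoxy}dimethylsilane | C[C@@H](O[Si](CC)(CC)CC)c1ccc(O[Si](C)(C)C(C)(C)C)c(Br)c1 | intermediate
5 | 3-bromo-1,1-dimethoxypropan-2-one | COC(OC)C(=O)CBr | starting material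
6 | 3,3-dimethoxy-2-oxopropyl acetate | CC(=O)OCC(=O)C(OC)OC | intermediate
7 | (2E)-2-(dimethoxymethyl)-4-oxobut-2-en-1-yl acetate | O=C/C=C(/C(OC)OC)COC(C)=O | intermediate
8 | {2-[(tert-butyldimethylsilyl)oxy]-5-[(1R)-1-(triethylsilyloxy)ethyl]phenyl}lithium | [Li]c1cc(ccc1O[Si](C)(C)C(C)(C)C)[C@@H](C)O[Si](CC)(CC)CC | intermediate
9 | butyl{2-[(tert-butyldimethylsilyl)oxy]-5-[(1R)-1-(triethylsilyloxy)ethyl]phenyl}zinc | CCCC[Zn]c1cc(ccc1O[Si](C)(C)C(C)(C)C)[C@@H](C)O[Si](CC)(CC)CC | intermediate
10 | (2E,4R)-4-{2-[(tert-butyldimethylsilyl)oxy]-5-[(1R)-1-(triethylsilyloxy)ethyl]phenyl}-2-(dimethoxymethyl)-4-hydroxybut-2-en-1-yl acetate | CC[Si](CC)(CC)O[C@H](C)c1ccc(O[Si](C)(C)C(C)(C)C)c(c1)[C@H](O)/C=C(/C(OC)OC)COC(C)=O | intermediate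
11 | (2E,4R)-2-(dimethoxymethyl)-4-hydroxy-4-{2-hydroxy-5-[(1R)-1-hydroxyethyl]phenyl}but-2-en-1-yl acetate | C[C@@H](O)c1ccc(O)c(c1)[C@H](O)/C=C(/C(OC)OC)COC(C)=O | intermediate
12 | (2R,3S)-2-(3,3-dimethoxyprop-1-en-2-yl)-5-[(1R)-1-hydroxyethyl]-2,3-dihydro-1-benzofuran-3-ol | COC(OC)C(=C)[C@H]1Oc2ccc([C@@H](C)O)cc2[C@@H]1O | intermediate
13 | (1R)-1-[(2R,3S)-2-(3,3-dimethoxyprop-1-en-2-yl)-3-{[(2E)-2-methylbut-2-enoyl]oxy}-2,3-dihydro-1-benzofuran-5-yl]ethyl (2E)-2-methylbut-2-enoate | COC(OC)C(=C)[C@H]1Oc2ccc([C@@H](C)OC(=O)/C(C)=C/C)cc2[C@@H]1OC(=O)/C(C)=C/C | intermediate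
14 | (1R)-1-[(2R,3S)-3-{[(2E)-2-methylbut-2-enoyl]oxy}-2-(3-oxoprop-1-en-2-yl)-2,3-dihydro-1-benzofuran-5-yl]ethyl (2E)-2-methylbut-2-enoate | C=C(C=O)[C@H]1Oc2ccc([C@@H](C)OC(=O)/C(C)=C/C)cc2[C@@H]1OC(=O)/C(C)=C/C | target

**Summary**

Total step count: 8 steps. Longest linear sequence: 6 steps (steps 1, 2, 3, 6, 7, 8).

Steps most likely to fail:

1. Step 6. The aryl transfer may show poor face selectivity, because the ortho silyloxy group and the acetal and acetate oxygens of 7 can compete for zinc; less likely, the ring closure may not be fully trans selective. Fallback: the carbinol is made without stereocontrol and corrected by a reagent-controlled reduction. It sets out from aryllithium 8 (from 4 and n-BuLi) and 7. Addition at −78 °C in THF gives the C4-epimeric carbinol (2E)-4-{2-[(tert-butyldimethylsilyl)oxy]-5-[(1R)-1-(triethylsilyloxy)ethyl]phenyl}-2-(dimethoxymethyl)-4-hydroxybut-2-en-1-yl acetate F1. Oxidation with MnO2 in CH2Cl2 gives the aryl enone (2E)-4-{2-[(tert-butyldimethylsilyl)oxy]-5-[(1R)-1-(triethylsilyloxy)ethyl]phenyl}-2-(dimethoxymethyl)-4-oxobut-2-en-1-yl acetate F2. Corey–Bakshi–Shibata reduction with (S)-2-methyl-CBS-oxazaborolidine and catecholborane at −78 °C (aryl group as the large substituent, 1,2-reduction only) should return the (4R) carbinol 10, now isolated. Treatment of 10 with Pd(PPh3)4 and TBAF as in step 6 rejoins the route at 12.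

2. Step 5. The ketone may react sluggishly with the stabilized ylide, and the product aldehyde may be olefinated a second time. Fallback: the enal is made by alkynylation and rearrangement. It sets out from 6. Ethynylmagnesium bromide (THF, −78 °C) adds to the ketone to give the tertiary propargylic alcohol 2-(dimethoxymethyl)-2-hydroxybut-3-yn-1-yl acetate F3. A Meyer–Schuster rearrangement (MoO2(acac)2, Ph3PAuCl, AgOTf, toluene, rt) then gives the enal, and the route is rejoined at 7.

3. Step 7. Acylation of two hindered benzylic secondary alcohols by a poorly electrophilic, α-branched unsaturated acyl donor may be slow, with competing ionization at the electron-rich benzylic positions. Fallback: the tiglates are built by olefination. It sets out from 12. Both hydroxyls are esterified with the unhindered 2-(diethoxyphosphoryl)propanoic acid (DCC, DMAP, CH2Cl2) to give (1R)-1-[(2R,3S)-3-{[2-(diethoxyphosphoryl)propanoyl]oxy}-2-(3,3-dimethoxyprop-1-en-2-yl)-2,3-dihydro-1-benzofuran-5-yl]ethyl 2-(diethoxyphosphoryl)propanoate F4. A Horner–Wadsworth–Emmons reaction with acetaldehyde (LiCl, DBU, MeCN) should then form both (E)-2-methylbut-2-enoates, and the route is rejoined at 13.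

**Further compounds**

F1 | step 6 | (2E)-4-{2-[(tert-butyldimethylsilyl)oxy]-5-[(1R)-1-(triethylsilyloxy)ethyl]phenyl}-2-(dimethoxymethyl)-4-hydroxybut-2-en-1-yl acetate, mixture of C4 epimers | CC[Si](CC)(CC)O[C@H](C)c1ccc(O[Si](C)(C)C(C)(C)C)c(c1)C(O)/C=C(/C(OC)OC)COC(C)=O
F2 | step 6 | (2E)-4-{2-[(tert-butyldimethylsilyl)oxy]-5-[(1R)-1-(triethylsilyloxy)ethyl]phenyl}-2-(dimethoxymethyl)-4-oxobut-2-en-1-yl acetate | CC[Si](CC)(CC)O[C@H](C)c1ccc(O[Si](C)(C)C(C)(C)C)c(c1)C(=O)/C=C(/C(OC)OC)COC(C)=O
F3 | step 5 | 2-(dimethoxymethyl)-2-hydroxybut-3-yn-1-yl acetate, racemic | CC(=O)OCC(O)(C#C)C(OC)OC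
F4 | step 7 | (1R)-1-[(2R,3S)-3-{[2-(diethoxyphosphoryl)propanoyl]oxy}-2-(3,3-dimethoxyprop-1-en-2-yl)-2,3-dihydro-1-benzofuran-5-yl]ethyl 2-(diethoxyphosphoryl)propanoate, mixture of epimers at the phosphonate-bearing carbons | COC(OC)C(=C)[C@H]1Oc2ccc([C@@H](C)OC(=O)C(C)P(=O)(OCC)OCC)cc2[C@@H]1OC(=O)C(C)P(=O)(OCC)OCC
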